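## Retrosynthetic overview

1. The target comes from chelation-controlled 8-O-demethylation of (R)-6,8-dimethoxy-3-(6-oxoundecyl)isochroman-1-one. Its side chain comes from cross-metathesis and hydrogenation of (R)-3-allyl-6,8-dimethoxyisochroman-1-one with dec-1-en-5-one (made from pent-4-enoyl chloride and pentylmagnesium bromide via the Weinreb amide).
2. The lactone comes from lactonisation of a 2-(2-hydroxyalkyl)benzoic acid. The carboxyl is put in by Vilsmeier formylation and Pinnick oxidation ortho to the side chain of (R)-1-(3,5-dimethoxyphenyl)pent-4-en-2-ol.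
3. The key C–C bond and the only stereocentre (C3) come from a Brown asymmetric carbonyl allylation that joins (3,5-dimethoxyphenyl)acetaldehyde with an allyl unit.
4. The aldehyde comes from (3,5-dimethoxyphenyl)acetic acid by reduction, then oxidation.
5. Ring order: the benzene ring is bought; the δ-lactone is the only ring formed (step 7), after the stereocentre is in place.

Assumption: the stereocentre is (R) at C3 (same sense as (R)-mellein), and "(+)-Ipc2BOMe" means the (−)-α-pinene-derived reagent COB([C@H]1C[C@H]2C[C@@H]([C@@H]1C)C2(C)C)[C@H]1C[C@H]2C[C@@H]([C@@H]1C)C2(C)C. The facial sense of this reagent is assigned from the known behaviour of the Brown reagents and should be confirmed on 7 (Mosher ester or chiral HPLC).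

## Route

Step 1
Reactants: 1 (3,5-dimethoxyphenyl)acetic acid
Product: 2 2-(3,5-dimethoxyphenyl)ethanol
Conditions: BH3·THF (1.5 equiv), THF, 0 °C → rt; H2O quench
Reagents that add atoms: none
Why: Borane reduction takes the carboxylic acid chemoselectively to the primary alcohol through an acyloxyborane, and the aryl methyl ethers are inert.

Step 2
Reactants: 2 2-(3,5-dimethoxyphenyl)ethanol
Product: 3 (3,5-dimethoxyphenyl)acetaldehyde
Conditions: Dess–Martin periodinane (1.2 equiv), CH2Cl2, 0 °C → rt; used crude at once
Reagents that add atoms: none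
Why: Dess–Martin oxidation stops at the aldehyde under near-neutral, non-aqueous conditions, which suits this enolisable, air-sensitive arylacetaldehyde.

Step 3
Reactants: 3 (3,5-dimethoxyphenyl)acetaldehyde; 4 allylmagnesium bromide
Product: 7 (R)-1-(3,5-dimethoxyphenyl)pent-4-en-2-ol, via B-allyldiisopinocampheylborane 5 (not isolated), via diisopinocampheylborinate ester 6 (not isolated)
Conditions: (+)-Ipc2BOMe (1.3 equiv), 4 (1.2 equiv), Et2O, 0 °C → rt, Mg salts filtered off; 3, −100 °C; then 3 M NaOH, 30% H2O2, 0 °C → rt
Reagents that add atoms: none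
Why: Brown asymmetric allylboration (carbonyl allylation): borane 5 transfers allyl through a closed chair six-membered transition state in which the (−)-α-pinene-derived Ipc groups direct attack to the Re face of the aldehyde, which sets the carbinol centre as (R) (about 90% ee or better expected), and oxidative work-up cleaves borinate 6.

Step 4
Reactants: 7 (R)-1-(3,5-dimethoxyphenyl)pent-4-en-2-ol
Product: 8 (R)-1-(3,5-dimethoxyphenyl)pent-4-en-2-yl acetate
Conditions: Ac2O, pyridine, DMAP (cat.), CH2Cl2, rt
Reagents that add atoms: acetic anhydride CC(=O)OC(C)=O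
Why: DMAP-catalysed O-acetylation protects the secondary alcohol, which the Vilsmeier reagent would otherwise formylate or chlorinate, and does not touch the C–O stereocentre.

Step 5
Reactants: 8 (R)-1-(3,5-dimethoxyphenyl)pent-4-en-2-yl acetate
Product: 10 (R)-1-(2-formyl-3,5-dimethoxyphenyl)pent-4-en-2-yl acetate, via aryl iminium salt 9 (not isolated)
Conditions: POCl3 (1.5 equiv), DMF, 0 → 60 °C; then aq. NaOAc, rt
Reagents that add atoms: N,N-dimethylformamide CN(C)C=O; water O
Why: Vilsmeier–Haack formylation (electrophilic aromatic substitution) attacks the ring carbon ortho to the side chain and para to a methoxy group (the two such carbons are equivalent and the carbon between the two methoxy groups is more hindered), and mild hydrolysis of iminium 9 gives the aldehyde with acetate, alkene and stereocentre untouched.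

Step 6
Reactants: 10 (R)-1-(2-formyl-3,5-dimethoxyphenyl)pent-4-en-2-yl acetate
Product: 11 (R)-2-(2-acetoxypent-4-en-1-yl)-4,6-dimethoxybenzoic acid
Conditions: NaClO2, NaH2PO4, 2-methylbut-2-ene (20 equiv), t-BuOH/H2O, 0 °C → rt
Reagents that add atoms: sodium chlorite [Na+].[O-]Cl=O
Why: Pinnick oxidation converts the electron-rich aryl aldehyde to the acid under buffered conditions while the excess trisubstituted alkene traps HOCl, so neither the ring nor the terminal alkene is chlorinated.

Step 7
Reactants: 11 (R)-2-(2-acetoxypent-4-en-1-yl)-4,6-dimethoxybenzoic acid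
Product: 13 (R)-3-allyl-6,8-dimethoxyisochroman-1-one, via hydroxy acid 12 (not isolated)
Conditions: LiOH·H2O, THF/MeOH/H2O, rt; then 2 M HCl to pH 1; p-TsOH (cat.), CH2Cl2, rt
Reagents that add atoms: none
Why: Saponification frees the secondary alcohol by acyl–oxygen cleavage, and on acidification δ-hydroxy acid 12 closes the six-membered lactone (acid-catalysed lactonisation) through attack of the alcohol oxygen on the carboxyl, so C3 keeps its (R) configuration.

Step 8
Reactants: 14 pent-4-enoyl chloride
Product: 15 N-methoxy-N-methylpent-4-enamide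
Conditions: MeNH(OMe)·HCl, Et3N (2.2 equiv), CH2Cl2, 0 °C → rt
Reagents that add atoms: N,O-dimethylhydroxylamine hydrochloride CNOC.Cl
Why: N-acylation of the hydroxylamine by the acid chloride (nucleophilic acyl substitution) gives the Weinreb amide cleanly.

Step 9
Reactants: 15 N-methoxy-N-methylpent-4-enamide; 16 n-pentylmagnesium bromide
Product: 18 dec-1-en-5-one, via magnesium chelate 17 (not isolated)
Conditions: THF, 0 °C; then 1 M HCl
Reagents that add atoms: none
Why: Weinreb ketone synthesis: the Grignard reagent adds once to give the stable five-membered chelate 17, which collapses to the ketone only on acidic work-up, so no tertiary alcohol forms and the terminal alkene is untouched.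

Step 10
Reactants: 13 (R)-3-allyl-6,8-dimethoxyisochroman-1-one; 18 dec-1-en-5-one
Product: 19 (R)-6,8-dimethoxy-3-[(2E)-6-oxoundec-2-en-1-yl]isochroman-1-one (E/Z mixture is acceptable)
Conditions: Grubbs II (5 mol%), 18 (3 equiv), CH2Cl2, 40 °C, N2 sweep
Reagents that add atoms: none
Why: Olefin cross-metathesis between two unhindered terminal alkenes is driven to the cross product by the threefold excess of the cheap ketone and loss of ethene, and lactone, ketone and C3 are inert to the Ru carbene.

Step 11
Reactants: 19 (R)-6,8-dimethoxy-3-[(2E)-6-oxoundec-2-en-1-yl]isochroman-1-one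
Product: 20 (R)-6,8-dimethoxy-3-(6-oxoundecyl)isochroman-1-one
Conditions: H2 (1 atm), 10% Pd/C, EtOAc, rt
Reagents that add atoms: none
Why: Heterogeneous catalytic hydrogenation saturates the disubstituted alkene of either geometry, while the dialkyl ketone, the lactone and the aryl ethers are not reduced at 1 atm and rt.

Step 12
Reactants: 20 (R)-6,8-dimethoxy-3-(6-oxoundecyl)isochroman-1-one
Product: 22 (R)-8-hydroxy-6-methoxy-3-(6-oxoundecyl)isochroman-1-one (target), via aryloxydichloroborane 21 (not isolated)
Conditions: BCl3 (1 M in CH2Cl2, 3 equiv), CH2Cl2, −78 → 0 °C; then H2O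
Reagents that add atoms: none
Why: Chelation-controlled Lewis-acid ether cleavage: BCl3 bridges the lactone carbonyl and the peri 8-methoxy oxygen, chloride removes that methyl to give 21, and hydrolysis frees the hydrogen-bonded phenol, while the unchelated 6-OMe, the ketone, the lactone and C3 are untouched.

## Compound list

1 | (3,5-dimethoxyphenyl)acetic acid | COc1cc(CC(=O)O)cc(OC)c1 | starting material
2 | 2-(3,5-dimethoxyphenyl)ethanol | COc1cc(CCO)cc(OC)c1 | intermediate
3 | (3,5-dimethoxyphenyl)acetaldehyde | COc1cc(CC=O)cc(OC)c1 | intermediate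
4 | allylmagnesium bromide | C=CC[Mg]Br | starting material
5 | B-allyldiisopinocampheylborane of the (−)-α-pinene series (each Ipc configured as in (+)-isopinocampheol) | C=CCB([C@H]1C[C@H]2C[C@@H]([C@@H]1C)C2(C)C)[C@H]1C[C@H]2C[C@@H]([C@@H]1C)C2(C)C | intermediate (not isolated)
6 | (R)-1-(3,5-dimethoxyphenyl)pent-4-en-2-yl diisopinocampheylborinate (Ipc groups as in 5) | C=CC[C@@H](OB([C@H]1C[C@H]2C[C@@H]([C@@H]1C)C2(C)C)[C@H]1C[C@H]2C[C@@H]([C@@H]1C)C2(C)C)Cc1cc(OC)cc(OC)c1 | intermediate (not isolated)
7 | (R)-1-(3,5-dimethoxyphenyl)pent-4-en-2-ol | C=CC[C@@H](O)Cc1cc(OC)cc(OC)c1 | intermediate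
8 | (R)-1-(3,5-dimethoxyphenyl)pent-4-en-2-yl acetate | C=CC[C@@H](OC(C)=O)Cc1cc(OC)cc(OC)c1 | intermediate
9 | N-{2-[(R)-2-acetoxypent-4-en-1-yl]-4,6-dimethoxybenzylidene}-N-methylmethanaminium dichlorophosphate | C=CC[C@@H](OC(C)=O)Cc1cc(OC)cc(OC)c1C=[N+](C)C.[O-]P(=O)(Cl)Cl | intermediate (not isolated)
10 | (R)-1-(2-formyl-3,5-dimethoxyphenyl)pent-4-en-2-yl acetate | C=CC[C@@H](OC(C)=O)Cc1cc(OC)cc(OC)c1C=O | intermediate
11 | (R)-2-(2-acetoxypent-4-en-1-yl)-4,6-dimethoxybenzoic acid | C=CC[C@@H](OC(C)=O)Cc1cc(OC)cc(OC)c1C(=O)O | intermediate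
12 | (R)-2-(2-hydroxypent-4-en-1-yl)-4,6-dimethoxybenzoic acid | C=CC[C@@H](O)Cc1cc(OC)cc(OC)c1C(=O)O | intermediate (not isolated)
13 | (R)-3-allyl-6,8-dimethoxyisochroman-1-one | C=CC[C@@H]1Cc2cc(OC)cc(OC)c2C(=O)O1 | intermediate
14 | pent-4-enoyl chloride | C=CCCC(=O)Cl | starting material
15 | N-methoxy-N-methylpent-4-enamide | C=CCCC(=O)N(C)OC | intermediate
16 | n-pentylmagnesium bromide | CCCCC[Mg]Br | starting material
17 | bromomagnesium 5-[methoxy(methyl)amino]dec-1-en-5-olate (tetrahedral chelate) | C=CCCC(CCCCC)(O[Mg]Br)N(C)OC | intermediate (not isolated)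
18 | dec-1-en-5-one | C=CCCC(=O)CCCCC | intermediate
19 | (R)-6,8-dimethoxy-3-[(2E)-6-oxoundec-2-en-1-yl]isochroman-1-one | CCCCCC(=O)CC/C=C/C[C@@H]1Cc2cc(OC)cc(OC)c2C(=O)O1 | intermediate
20 | (R)-6,8-dimethoxy-3-(6-oxoundecyl)isochroman-1-one | CCCCCC(=O)CCCCC[C@@H]1Cc2cc(OC)cc(OC)c2C(=O)O1 | intermediate
21 | (R)-8-(dichloroboryloxy)-6-methoxy-3-(6-oxoundecyl)isochroman-1-one | CCCCCC(=O)CCCCC[C@@H]1Cc2cc(OC)cc(OB(Cl)Cl)c2C(=O)O1 | intermediate (not isolated)
22 | (R)-8-hydroxy-6-methoxy-3-(6-oxoundecyl)isochroman-1-one | CCCCCC(=O)CCCCC[C@@H]1Cc2cc(OC)cc(O)c2C(=O)O1 | target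

## Count and risks

Total step count: 12. Longest linear sequence: 10 steps (steps 1–7, then 10–12); steps 8–9 are a two-step branch that supplies ketone 18.

The three steps most likely to fail:

Step 3. Aldehyde 3 is enolisable and prone to self-condensation, and the ee of the allylboration falls if magnesium salts or warming intrude. The fallback sets out from alcohol 2 and comes back at 7, bypassing the isolated aldehyde. It is an iridium-catalysed transfer-hydrogenative carbonyl allylation: 2 with allyl acetate, [Ir(cod)Cl]2, (R)-BINAP, 4-chloro-3-nitrobenzoic acid and Cs2CO3 in THF at 100 °C. The alcohol is dehydrogenated in the flask to 3, which is trapped at once by the chiral allyl-iridium species. The ligand antipode has to be confirmed against 7 from step 3 by chiral HPLC. This fallback makes no compound outside the list (F0).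

Step 5. The formylation may stall or give some of the isomer formylated between the two methoxy groups. The fallback sets out from 7 (steps 4–6 are then not needed) and comes back at hydroxy acid 12, which is lactonised to 13 as in the second half of step 7. NBS in MeCN at 0 °C brominates the ring ortho to the side chain and para to a methoxy group to give (R)-1-(2-bromo-3,5-dimethoxyphenyl)pent-4-en-2-ol F1. n-BuLi (2.2 equiv) in THF at −78 °C removes the OH proton and exchanges bromine for lithium to give lithium (R)-1-(2-lithio-3,5-dimethoxyphenyl)pent-4-en-2-olate F2. This is quenched with CO2 and acidified to give 12. The carboxyl is thus brought in by halogen–metal exchange and carboxylation, not by formylation and oxidation.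

Step 10. Cross-metathesis between two type-I alkenes is statistical and can suffer olefin migration, which costs precious 13. The fallback sets out from 13 and comes back at 20, so step 11 is also skipped. Hydroboration with 9-BBN in THF gives (R)-3-[3-(9-borabicyclo[3.3.1]nonan-9-yl)propyl]-6,8-dimethoxyisochroman-1-one F3. Oxidation with NaBO3·4H2O gives (R)-3-(3-hydroxypropyl)-6,8-dimethoxyisochroman-1-one F4. I2, PPh3 and imidazole in CH2Cl2 give (R)-3-(3-iodopropyl)-6,8-dimethoxyisochroman-1-one F5. The primary radical from F5 ((Me3Si)3SiH, AIBN, toluene, 80 °C, slow addition) adds in a Giese conjugate addition to commercial oct-1-en-3-one (4 equiv) to give 20 directly.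

## Further compounds

F0 | step 3 | none | none
F1 | step 5 | (R)-1-(2-bromo-3,5-dimethoxyphenyl)pent-4-en-2-ol | C=CC[C@@H](O)Cc1cc(OC)cc(OC)c1Br
F2 | step 5 | lithium (R)-1-(2-lithio-3,5-dimethoxyphenyl)pent-4-en-2-olate | C=CC[C@@H](O[Li])Cc1cc(OC)cc(OC)c1[Li]
F3 | step 10 | (R)-3-[3-(9-borabicyclo[3.3.1]nonan-9-yl)propyl]-6,8-dimethoxyisochroman-1-one | C(CCB1C2CCCC1CCC2)[C@@H]1Cc2cc(OC)cc(OC)c2C(=O)O1
F4 | step 10 | (R)-3-(3-hydroxypropyl)-6,8-dimethoxyisochroman-1-one | OCCC[C@@H]1Cc2cc(OC)cc(OC)c2C(=O)O1
F5 | step 10 | (R)-3-(3-iodopropyl)-6,8-dimethoxyisochroman-1-one | ICCC[C@@H]1Cc2cc(OC)cc(OC)c2C(=O)O1
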